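Spend a small charge of substrate on arithmetic first, and ask what the flask below still holds when half of it is converted.

| flask | substrate | partner | free catalyst | remark |
|---|---|---|---|---|
| midnight | 0.020 M | 0.021 M | 40 µM | the very flask that is asked about, followed so far |
| spring | 0.013 M | 0.021 M | 40 µM | run made earlier |
| flask | 0.020 M | 0.0210 M | 40 µM |  |

| run | time / h | product / % | substrate / % |
|---|---|---|---|
| midnight | 0.833 | 2.7 | 97.3 |
| midnight | 1.50 | 5.6 | 94.4 |
| midnight | 3.00 | 12.1 | 88.3 |
| midnight | 5.00 | 18.1 | 81.9 |
| midnight | 10.0 | 33.3 | 67.0 |
| spring | 1.33 | 7.1 | 93.1 |
| spring | 4.00 | 20.5 | 79.4 |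
| spring | 6.00 | 29.3 | 71.0 |
| spring | 10.0 | 43.1 | 55.0 |
| spring | 15.0 | 58.7 | 42.2 |

(each reading ± 0.5 percentage points)

1. factor on the rate of making product when 50% of the substrate are converted if free catalyst is charged twice over
2. factor on the rate when 50% of the substrate are converted if free catalyst is charged at 200 µM instead

- no earlier run changes the charge of free catalyst; that part of a forecast is a guess

Compare the early readings: up to its second reading the midnight run makes product at an average of 7.47 × 10⁻⁴ M h⁻¹ and up to its first the spring run at an average of 6.94 × 10⁻⁴ M h⁻¹, though the spring charge of substrate is 0.650 of the midnight one, so look for the order of the rate in c_partner, which no reading shows. Subtract the product due at 50% from the partner charged and get 0.0110 M, the c_partner left at that conversion if partner is spent one for one with product, the partner margin. But this margin holds no term for the catalyst, so with a rate proportional to the catalyst charged, my reckoning gives 2 for the doubled charge and 5.00 for 200 µM, and no earlier run tests either figure. The forecast, with its words “I therefore shade slightly below linear”, stands a little lower at 1.9 and 4.5.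

The simulation gives 4.47 for the doubled charge and 13.9 for 200 µM, both above my reckoning.

    partner + free catalyst ⇌ catalyst intermediate A (K = 1200 M⁻¹, k = 2900 M⁻¹ h⁻¹)
    catalyst intermediate A → catalyst intermediate B (k = 110 h⁻¹)
    catalyst intermediate B → released group + catalyst intermediate C (k = 1200 h⁻¹)
    substrate + catalyst intermediate C ⇌ catalyst intermediate D (K = 95.0 M⁻¹, k = 6200 M⁻¹ h⁻¹)
    catalyst intermediate D ⇌ catalyst intermediate E (K = 1.80, k = 15000 h⁻¹)
    catalyst intermediate E → free catalyst + product (k = 130 h⁻¹)
    partner → decomposed reagent (k = 0.0500 h⁻¹)

Hold the margin of 0.0110 M against the flask at 20.0 h, when substrate stands at 51% and not yet at the conversion of the margin: c_partner is 0.00218 M there, and the gap of 0.00882 M lies close to the 0.00901 M of decomposed reagent. Take the path to decomposed reagent away and the rate at 50% comes out 3.07 times the actual one. For the flask charged at 200 µM, divide the factor by the increase in catalyst and get 2.78, less than the 5.05 by which the margin exceeds the c_partner of the flask charged at 40 µM at 20.0 h.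

(The data were generated by integration with constants of no real substance, and the scatter is random.)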